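Would raising the partner from Friday's 0.700 equiv to Monday's 0.910 equiv take the lead away from the open intermediate by 2.5 h, or should I leave the charge alone?

all flasks: substrate 0.21 M

| charge | partner | remark | time |
|---|---|---|---|
| red | 0.57 equiv | run made earlier |  |
| teal | 0.64 equiv | run made earlier |  |
| Monday's | 0.910 equiv |  | 2.5 h |
| Friday's | 0.700 equiv |  | 2.5 h |

| run | time / min | substrate / % | isomer of the product / % | target / % | open intermediate / % |
|---|---|---|---|---|---|
| red | 6.00 | 39.6 | 0 | 0 | 29.3 |
| red | 12.0 | 22.7 | 2.2 | 1.9 | 39.6 |
| red | 20.0 | 15.5 | 3.4 | 4.1 | 48.7 |
| red | 40.0 | 9.6 | 9.2 | 8.3 | 53.4 |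
| red | 80.0 | 3.9 | 17.4 | 17.6 | 56.9 |
| teal | 6.00 | 40.9 | 0.8 | 0.2 | 29.8 |
| teal | 20.0 | 16.1 | 3.0 | 5.7 | 46.9 |
| teal | 40.0 | 8.5 | 9.5 | 12.2 | 51.9 |
| teal | 50.0 | 5.9 | 13.2 | 13.2 | 53.1 |
| teal | 80.0 | 2.7 | 19.7 | 19.8 | 52.6 |

(each reading ± 1 percentage point)

- which of these there is most of at the end, counted by the substrate in it, Monday's (open intermediate / target / isomer of the product / substrate)
- which of these there is most of at the end, counted by the substrate in it, Friday's (open intermediate / target / isomer of the product / substrate)
- how much there is at the end of the one of these that leads, in percent of the substrate charged: Monday's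
- how much there is at the end of the one of these that leads, in percent of the substrate charged: Friday's

- the numbers in the tables scatter by 1 percentage point (one standard deviation)
- a reading of substrate is of its free form alone

I treated the open intermediate as the large thing, the whole charge, and reckoned only the correction: the substrate that had gone on to target and isomer of the product. At the last readings the four species summed to 95.8% in red and 94.8% in teal, so I let them stand for the charge. Red gave 0.614 and teal 0.617 of target plus isomer, as a fraction of the substrate charged, per equivalent of partner charged. Pooled, this product yield per equivalent of partner was Φ = 0.616.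

I carried Φ forward to 2.5 h as a plain assumption, though it was read at an earlier time. That put my estimate of the open intermediate at one minus Φ times the equivalents: 56.9% on Friday's and 44.0% on Monday's. Target and isomer stood level in red, so I gave each half of the correction, an estimated 28.0% each on Monday's, less than the estimated intermediate. So I would not raise the charge to unseat the intermediate.

The forecast also named the open intermediate for both, but at 30% on Monday's and 32% on Friday's, on the ground that “The intermediate then decays first-order”.

The open intermediate led both flasks, at 43.1% on Monday's and 51.0% on Friday's.

    substrate → open intermediate (k = 0.00130 s⁻¹)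
    2 second intermediate → homo product (k = 0.00220 M⁻¹ s⁻¹)
    target ⇌ isomer of the product (K = 1.10, k = 0.00300 s⁻¹)
    substrate ⇌ dormant form (K = 1.30, k = 0.00160 s⁻¹)
    partner → second intermediate (k = 8.30 × 10⁻⁴ s⁻¹)
    open intermediate + second intermediate → target (k = 0.00410 M⁻¹ s⁻¹)

Φ from these flasks came to 0.609 on Monday's and 0.678 on Friday's, where the partner, the limiting reagent, ended with 0.0570% of its charge free. The main reason for the gap between the two flasks is their difference in equivalents of partner: with Friday's charge in place of its own, Monday's open intermediate goes from 43.1% to 51.0%. In a neighbour of Friday's charged with 1.80 equiv of partner, Φ fell to 0.408, and the isomer of the product led at 38.4%, with the open intermediate at 25.0%.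

The runs stem from a simulated flask with made-up constants; scatter was added.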